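The three flavan units are joined last by cationic C4 arylation at both interflavan bonds (top C4–mid C8, mid C4–bottom C6). The top and bottom units come from (−)-epicatechin, and the middle flavan is built de novo. Its ring C is closed at the aryl ether bond O1–C8a. Ring A of this unit is 1,3,5-trioxygenated (C5, C7, C8a), so a fluorine kept from 1,3,5-trifluorobenzene stands in for O1 and is displaced by the C2 alkoxide of an acyclic, syn-aldol-derived 1,3-diarylpropane-1,3-diol. One operation gives the chroman with the 2,3-cis array untouched, completes the phloroglucinol pattern, and leaves a free C4–OH as leaving group for the 4β→6 coupling.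

Key step: step 7

Remark: flavan numbering (O1, C2, C3, C4, C4a, C5 to C8, C8a; rings A, B, C) is used for every unit. The carbinol carbon that becomes C4 of the middle unit (C1 of 12, C4 of 13) should form as a mixture of epimers and is written without configuration, because it is erased when C4 ionises in step 11.

Step 1
Reactants: 1 (S)-4-benzyl-1,3-oxazolidin-2-one; 2 2-(benzyloxy)acetyl chloride
Product: 3 (S)-4-benzyl-3-[2-(benzyloxy)acetyl]-1,3-oxazolidin-2-one
Conditions: n-BuLi, THF, −78 °C; then 2, −78 → 0 °C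
Reagents that add atoms: none
Why: N-acylation of the lithiated oxazolidinone by the acid chloride, which does not touch the auxiliary stereocenter.

Step 2
Reactants: 3 (S)-4-benzyl-3-[2-(benzyloxy)acetyl]-1,3-oxazolidin-2-one; 4 3,4-bis(benzyloxy)benzaldehyde
Product: 6 (S)-4-benzyl-3-[(2S,3R)-2-(benzyloxy)-3-[3,4-bis(benzyloxy)phenyl]-3-hydroxypropanoyl]-1,3-oxazolidin-2-one, via Z-boron enolate 5 (not isolated)
Conditions: Bu2BOTf, Et3N, CH2Cl2, −78 → 0 °C; then 4, −78 → 0 °C; H2O2, MeOH, pH 7 buffer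
Reagents that add atoms: none
Why: Evans syn glycolate aldol through the Z-boron enolate and a chair Zimmerman–Traxler transition state, in which the benzyl group of the auxiliary shields one enolate face so that C2 (S) and C3 (R) are set syn, the array that becomes C3 and C2 of an epicatechin unit.

Step 3
Reactants: 6 (S)-4-benzyl-3-[(2S,3R)-2-(benzyloxy)-3-[3,4-bis(benzyloxy)phenyl]-3-hydroxypropanoyl]-1,3-oxazolidin-2-one
Product: 7 (2S,3R)-2-(benzyloxy)-3-[3,4-bis(benzyloxy)phenyl]-3-hydroxy-N-methoxy-N-methylpropanamide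
Conditions: Me3Al, MeNH(OMe)·HCl, CH2Cl2, −20 → 0 °C
Reagents that add atoms: N,O-dimethylhydroxylamine hydrochloride, CNOC.Cl
Why: Weinreb amide formation by aluminium amide transamidation of the imide, assisted by the free β-hydroxyl, with no stereocenter involved.

Step 4
Reactants: 8 1,3,5-trifluorobenzene
Product: 9 1,3-bis(benzyloxy)-5-fluorobenzene
Conditions: BnOH (2.05 equiv), NaH, THF/DMPU, 0 → 70 °C
Reagents that add atoms: benzyl alcohol, OCc1ccccc1
Why: two successive SNAr displacements of fluoride by benzyloxide, each of which makes the ring less electrophilic so that the third fluorine should remain.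

Step 5
Reactants: 9 1,3-bis(benzyloxy)-5-fluorobenzene; 7 (2S,3R)-2-(benzyloxy)-3-[3,4-bis(benzyloxy)phenyl]-3-hydroxy-N-methoxy-N-methylpropanamide
Product: 11 (2S,3R)-2-(benzyloxy)-1-[2,4-bis(benzyloxy)-6-fluorophenyl]-3-[3,4-bis(benzyloxy)phenyl]-3-hydroxypropan-1-one, via aryllithium 10 (not isolated)
Conditions: 9 (2.4 equiv), n-BuLi (2.3 equiv), THF, −78 °C; then 7, −78 °C; aq. NH4Cl at −78 °C
Reagents that add atoms: none
Why: directed ortho-lithiation at the C–H flanked by F and OBn followed by Weinreb ketone synthesis, in which the first equivalent of 10 only deprotonates the hydroxyl and the chelated tetrahedral adduct should prevent over-addition and retro-aldol cleavage until the cold quench, the temperature being held at −78 °C so that 10 does not lose LiF.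

Step 6
Reactants: 11 (2S,3R)-2-(benzyloxy)-1-[2,4-bis(benzyloxy)-6-fluorophenyl]-3-[3,4-bis(benzyloxy)phenyl]-3-hydroxypropan-1-one
Product: 12 (1RS,2S,3R)-2-(benzyloxy)-1-[2,4-bis(benzyloxy)-6-fluorophenyl]-3-[3,4-bis(benzyloxy)phenyl]propane-1,3-diol
Conditions: NaBH4, CeCl3·7H2O, MeOH/THF, −40 → 0 °C
Reagents that add atoms: none
Why: Luche reduction of the aryl ketone under non-basic conditions, which should avoid enolisation at C2 and premature fluoride displacement, the new carbinol centre being formed as a harmless mixture.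

Step 7
Reactants: 12 (1RS,2S,3R)-2-(benzyloxy)-1-[2,4-bis(benzyloxy)-6-fluorophenyl]-3-[3,4-bis(benzyloxy)phenyl]propane-1,3-diol
Product: 13 (2R,3R,4RS)-3,5,7-tris(benzyloxy)-2-[3,4-bis(benzyloxy)phenyl]chroman-4-ol
Conditions: KH (2.5 equiv), THF/DMPU 4:1, 0 → 60 °C; aq. NH4Cl
Reagents that add atoms: none
Why: KH converts both hydroxyls into potassium alkoxides, and the alkoxide on the ring B side (future O1) adds to the fluorine-bearing carbon of ring A (future C8a) to give a Meisenheimer complex whose charge on C8, C6 and C4a is stabilised inductively by the benzyloxy-bearing carbons C7 and C5, which are meta to the site of attack and so do not donate into it; loss of fluoride then restores the arene (addition–elimination SNAr). The closest known reaction type is the intramolecular SNAr etherification of non-activated and 3,5-dialkoxy fluoroarenes by tethered alkoxides to give chromans. Ring C (O1, C2, C3, C4, C4a, C8a) closes in a 6-exo-trig mode. No stereocenter is created: the C–O bond at C2 is never broken, so C2 (R) and C3 (R) from the aldol step are carried over with retention and the syn array becomes the 2,3-cis flavan. The step needs chemoselectivity among the oxygens, which the substrate secures: O3 is benzylated so no five-membered benzofuran can form, the C4 alkoxide could only close a four-membered ring, there is a single C–F bond, and the C4–OH simply survives as its alkoxide.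

Step 8
Reactants: 14 (−)-epicatechin
Product: 15 5,7,3',4'-tetra-O-benzyl-(−)-epicatechin
Conditions: BnBr (4.4 equiv), K2CO3, DMF, 0 °C → rt, N2
Reagents that add atoms: benzyl bromide, BrCc1ccccc1
Why: Williamson etherification of the four phenols, the secondary 3-OH not being deprotonated by carbonate.

Step 9
Reactants: 15 5,7,3',4'-tetra-O-benzyl-(−)-epicatechin
Product: 16 8-bromo-5,7,3',4'-tetra-O-benzyl-(−)-epicatechin
Conditions: NBS (1.0 equiv), CH2Cl2, −78 °C → rt
Reagents that add atoms: N-bromosuccinimide, O=C1CCC(=O)N1Br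
Why: electrophilic aromatic bromination, which should occur at C8, the more accessible of the two activated positions of ring A.

Step 10
Reactants: 16 8-bromo-5,7,3',4'-tetra-O-benzyl-(−)-epicatechin
Product: 17 (2R,3R,4S)-5,7-bis(benzyloxy)-2-[3,4-bis(benzyloxy)phenyl]-8-bromo-4-(2-ethoxyethoxy)chroman-3-ol
Conditions: DDQ (2 equiv), 2-ethoxyethanol, CH2Cl2, rt
Reagents that add atoms: 2-ethoxyethanol, CCOCCO
Why: benzylic oxidation by DDQ (hydride abstraction at C4) gives the ring-A-stabilised cation, which the alcohol should trap anti to the 3-OH to set the 4β ether.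

Step 11
Reactants: 13 (2R,3R,4RS)-3,5,7-tris(benzyloxy)-2-[3,4-bis(benzyloxy)phenyl]chroman-4-ol; 16 8-bromo-5,7,3',4'-tetra-O-benzyl-(−)-epicatechin
Product: 18 3,5,7,3',4'-penta-O-benzylepicatechin-(4β→6)-8-bromo-5,7,3',4'-tetra-O-benzylepicatechin
Conditions: 16 (3 equiv), TMSOTf (0.3 equiv), 4 Å molecular sieves, CH2Cl2, −78 → −20 °C, slow addition of 13
Reagents that add atoms: none
Why: Friedel–Crafts-type arylation in which acid ionises the C4–OH of 13 to the 2,4,6-trialkoxybenzylic cation, and ring A of 16, with C8 blocked by bromine, should attack through C6 anti to the 3-OBn group to set the new C4 centre 4β (3,4-trans).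

Step 12
Reactants: 17 (2R,3R,4S)-5,7-bis(benzyloxy)-2-[3,4-bis(benzyloxy)phenyl]-8-bromo-4-(2-ethoxyethoxy)chroman-3-ol; 18 3,5,7,3',4'-penta-O-benzylepicatechin-(4β→6)-8-bromo-5,7,3',4'-tetra-O-benzylepicatechin
Product: 19 8-bromo-5,7,3',4'-tetra-O-benzylepicatechin-(4β→8)-3,5,7,3',4'-penta-O-benzylepicatechin-(4β→6)-8-bromo-5,7,3',4'-tetra-O-benzylepicatechin
Conditions: 17 (1.2 equiv), TMSOTf (0.2 equiv), CH2Cl2, −78 → −40 °C
Reagents that add atoms: none
Why: Friedel–Crafts-type arylation in which the C4 cation from 17 (kept from self-condensation by its C8 bromine) should be attacked by C8 of the middle unit of 18, the most accessible free ring A position, anti to the 3-OH to set the top C4 centre 4β.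

Step 13
Reactants: 19 8-bromo-5,7,3',4'-tetra-O-benzylepicatechin-(4β→8)-3,5,7,3',4'-penta-O-benzylepicatechin-(4β→6)-8-bromo-5,7,3',4'-tetra-O-benzylepicatechin
Product: 20 epicatechin-(4β→8)-epicatechin-(4β→6)-epicatechin (target)
Conditions: H2 (1 atm), Pd(OH)2/C, Et3N (2.5 equiv), THF/MeOH/H2O, rt
Reagents that add atoms: none
Why: catalytic hydrogenolysis of the thirteen benzyl ethers with concurrent hydrodebromination of both aryl bromides, Et3N buffering the HBr so that the acid-labile interflavan bonds and all stereocenters should be preserved.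

Compound list
1 | (S)-4-benzyl-1,3-oxazolidin-2-one | O=C1OC[C@H](Cc2ccccc2)N1 | starting material
2 | 2-(benzyloxy)acetyl chloride | O=C(Cl)COCc1ccccc1 | starting material
3 | (S)-4-benzyl-3-[2-(benzyloxy)acetyl]-1,3-oxazolidin-2-one | O=C1OC[C@H](Cc2ccccc2)N1C(=O)COCc1ccccc1 | intermediate
4 | 3,4-bis(benzyloxy)benzaldehyde | O=Cc1ccc(OCc2ccccc2)c(OCc2ccccc2)c1 | starting material
5 | (Z)-dibutylboron enolate of 3 (boryloxy and benzyloxy groups cis) | CCCCB(CCCC)O/C(=C\OCc1ccccc1)N1C(=O)OC[C@@H]1Cc1ccccc1 | intermediate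
6 | (S)-4-benzyl-3-[(2S,3R)-2-(benzyloxy)-3-[3,4-bis(benzyloxy)phenyl]-3-hydroxypropanoyl]-1,3-oxazolidin-2-one | O=C1OC[C@H](Cc2ccccc2)N1C(=O)[C@@H](OCc1ccccc1)[C@H](O)c1ccc(OCc2ccccc2)c(OCc2ccccc2)c1 | intermediate
7 | (2S,3R)-2-(benzyloxy)-3-[3,4-bis(benzyloxy)phenyl]-3-hydroxy-N-methoxy-N-methylpropanamide | CON(C)C(=O)[C@@H](OCc1ccccc1)[C@H](O)c1ccc(OCc2ccccc2)c(OCc2ccccc2)c1 | intermediate
8 | 1,3,5-trifluorobenzene | Fc1cc(F)cc(F)c1 | starting material
9 | 1,3-bis(benzyloxy)-5-fluorobenzene | Fc1cc(OCc2ccccc2)cc(OCc2ccccc2)c1 | intermediate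
10 | [2,4-bis(benzyloxy)-6-fluorophenyl]lithium | [Li]c1c(F)cc(OCc2ccccc2)cc1OCc1ccccc1 | intermediate
11 | (2S,3R)-2-(benzyloxy)-1-[2,4-bis(benzyloxy)-6-fluorophenyl]-3-[3,4-bis(benzyloxy)phenyl]-3-hydroxypropan-1-one | O=C(c1c(F)cc(OCc2ccccc2)cc1OCc1ccccc1)[C@@H](OCc1ccccc1)[C@H](O)c1ccc(OCc2ccccc2)c(OCc2ccccc2)c1 | intermediate
12 | (1RS,2S,3R)-2-(benzyloxy)-1-[2,4-bis(benzyloxy)-6-fluorophenyl]-3-[3,4-bis(benzyloxy)phenyl]propane-1,3-diol | OC(c1c(F)cc(OCc2ccccc2)cc1OCc1ccccc1)[C@@H](OCc1ccccc1)[C@H](O)c1ccc(OCc2ccccc2)c(OCc2ccccc2)c1 | intermediate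
13 | (2R,3R,4RS)-3,5,7-tris(benzyloxy)-2-[3,4-bis(benzyloxy)phenyl]chroman-4-ol (3,5,7,3',4'-penta-O-benzyl-4-hydroxyepicatechin) | c1c(OCc2ccccc2)cc(OCc2ccccc2)c2c1O[C@H](c1ccc(OCc3ccccc3)c(OCc3ccccc3)c1)[C@H](OCc1ccccc1)C2O | intermediate
14 | (−)-epicatechin, (2R,3R)-2-(3,4-dihydroxyphenyl)chroman-3,5,7-triol | Oc1cc(O)c2c(c1)O[C@H](c1ccc(O)c(O)c1)[C@H](O)C2 | starting material
15 | 5,7,3',4'-tetra-O-benzyl-(−)-epicatechin, (2R,3R)-5,7-bis(benzyloxy)-2-[3,4-bis(benzyloxy)phenyl]chroman-3-ol | c1c(OCc2ccccc2)cc(OCc2ccccc2)c2c1O[C@H](c1ccc(OCc3ccccc3)c(OCc3ccccc3)c1)[C@H](O)C2 | intermediate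
16 | 8-bromo-5,7,3',4'-tetra-O-benzyl-(−)-epicatechin, (2R,3R)-5,7-bis(benzyloxy)-2-[3,4-bis(benzyloxy)phenyl]-8-bromochroman-3-ol | Brc1c(OCc2ccccc2)cc(OCc2ccccc2)c2c1O[C@H](c1ccc(OCc3ccccc3)c(OCc3ccccc3)c1)[C@H](O)C2 | intermediate
17 | (2R,3R,4S)-5,7-bis(benzyloxy)-2-[3,4-bis(benzyloxy)phenyl]-8-bromo-4-(2-ethoxyethoxy)chroman-3-ol (4β ether of 16) | Brc1c(OCc2ccccc2)cc(OCc2ccccc2)c2c1O[C@H](c1ccc(OCc3ccccc3)c(OCc3ccccc3)c1)[C@H](O)[C@H]2OCCOCC | intermediate
18 | 3,5,7,3',4'-penta-O-benzylepicatechin-(4β→6)-8-bromo-5,7,3',4'-tetra-O-benzylepicatechin | c1c(OCc2ccccc2)cc(OCc2ccccc2)c2c1O[C@H](c1ccc(OCc3ccccc3)c(OCc3ccccc3)c1)[C@H](OCc1ccccc1)[C@H]2c1c(OCc2ccccc2)c(Br)c2c(c1OCc1ccccc1)C[C@@H](O)[C@@H](c1ccc(OCc3ccccc3)c(OCc3ccccc3)c1)O2 | intermediate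
19 | 8-bromo-5,7,3',4'-tetra-O-benzylepicatechin-(4β→8)-3,5,7,3',4'-penta-O-benzylepicatechin-(4β→6)-8-bromo-5,7,3',4'-tetra-O-benzylepicatechin | Brc1c(OCc2ccccc2)cc(OCc2ccccc2)c2c1O[C@H](c1ccc(OCc3ccccc3)c(OCc3ccccc3)c1)[C@H](O)[C@H]2c1c(OCc2ccccc2)cc(OCc2ccccc2)c2c1O[C@H](c1ccc(OCc3ccccc3)c(OCc3ccccc3)c1)[C@H](OCc1ccccc1)[C@H]2c1c(OCc2ccccc2)c(Br)c2c(c1OCc1ccccc1)C[C@@H](O)[C@@H](c1ccc(OCc3ccccc3)c(OCc3ccccc3)c1)O2 | intermediate
20 | epicatechin-(4β→8)-epicatechin-(4β→6)-epicatechin | Oc1cc(O)c2c(c1)O[C@H](c1ccc(O)c(O)c1)[C@H](O)[C@H]2c1c(O)cc(O)c2c1O[C@H](c1ccc(O)c(O)c1)[C@H](O)[C@H]2c1c(O)cc2c(c1O)C[C@@H](O)[C@@H](c1ccc(O)c(O)c1)O2 | target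

Total step count: 13.
Longest linear sequence: 9 steps (1, 2, 3, 5, 6, 7, 11, 12, 13).

Steps most likely to fail

Step 7. The addition–elimination at the electron-rich, non-activated fluoroarene carbon may be so slow that, at the temperature needed, the dipotassium alkoxide degrades (attack on benzyl ethers, base-induced fragmentation) before ring C closes. The fallback sets out from ketone 11 and uses its carbonyl as an ortho activator: Cs2CO3 in MeCN at 0 °C should close ring C by acyl-activated SNAr under very mild conditions to give (2R,3S)-3,5,7-tris(benzyloxy)-2-[3,4-bis(benzyloxy)phenyl]chroman-4-one F1. This is reduced at once with NaBH4/CeCl3·7H2O in MeOH/THF at −40 °C, before the C3 centre next to the carbonyl can epimerise, and the route is rejoined at 13.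

Step 5. The ortho-fluoroaryllithium may lose LiF (benzyne formation) before it has acylated the hindered amide, or the lithium aldolate may cleave by retro-aldol. The fallback sets out from 7 and uses a more reactive electrophile. Silylation (TBSOTf, 2,6-lutidine, CH2Cl2) should give (2S,3R)-2-(benzyloxy)-3-[3,4-bis(benzyloxy)phenyl]-3-[(tert-butyldimethylsilyl)oxy]-N-methoxy-N-methylpropanamide F2. Reduction with i-Bu2AlH in THF at −78 °C should give (2S,3R)-2-(benzyloxy)-3-[3,4-bis(benzyloxy)phenyl]-3-[(tert-butyldimethylsilyl)oxy]propanal F3, to which 10 adds rapidly at −78 °C to give (1RS,2R,3R)-2-(benzyloxy)-1-[2,4-bis(benzyloxy)-6-fluorophenyl]-3-[3,4-bis(benzyloxy)phenyl]-3-[(tert-butyldimethylsilyl)oxy]propan-1-ol F4. Desilylation with Bu4NF in THF rejoins the route at 12, so that step 6 is not needed.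

Step 11. Cation 13 may alkylate the free C8 of a second molecule of 13, or of product 18, faster than it is captured by the hindered, bromine-deactivated C6 of 16, which would lead to oligomerisation. The fallback sets out from 13 and 17, reverses the order of assembly and uses orthogonal activation. Treatment of 13 with 2,6-dimethylbenzenethiol and BF3·OEt2 in CH2Cl2 at −78 °C should give 4β-[(2,6-dimethylphenyl)sulfanyl]-3,5,7,3',4'-penta-O-benzylepicatechin F5, whose C–S bond should be inert to hard Lewis acids. Coupling of 17 with F5 (BF3·OEt2, CH2Cl2, −78 °C) through the free C8 of F5 should give 8-bromo-5,7,3',4'-tetra-O-benzylepicatechin-(4β→8)-4β-[(2,6-dimethylphenyl)sulfanyl]-3,5,7,3',4'-penta-O-benzylepicatechin F6, an electrophile with no free C8 left for self-condensation. Thiophilic activation with AgOTf in CH2Cl2 at −40 °C in the presence of 16 should then form the 4β→6 bond and rejoin the route at 19.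

Further compounds
F1 | step 7 | (2R,3S)-3,5,7-tris(benzyloxy)-2-[3,4-bis(benzyloxy)phenyl]chroman-4-one | c1c(OCc2ccccc2)cc(OCc2ccccc2)c2c1O[C@H](c1ccc(OCc3ccccc3)c(OCc3ccccc3)c1)[C@H](OCc1ccccc1)C2=O
F2 | step 5 | (2S,3R)-2-(benzyloxy)-3-[3,4-bis(benzyloxy)phenyl]-3-[(tert-butyldimethylsilyl)oxy]-N-methoxy-N-methylpropanamide | CON(C)C(=O)[C@@H](OCc1ccccc1)[C@H](O[Si](C)(C)C(C)(C)C)c1ccc(OCc2ccccc2)c(OCc2ccccc2)c1
F3 | step 5 | (2S,3R)-2-(benzyloxy)-3-[3,4-bis(benzyloxy)phenyl]-3-[(tert-butyldimethylsilyl)oxy]propanal | O=C[C@@H](OCc1ccccc1)[C@H](O[Si](C)(C)C(C)(C)C)c1ccc(OCc2ccccc2)c(OCc2ccccc2)c1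
F4 | step 5 | (1RS,2R,3R)-2-(benzyloxy)-1-[2,4-bis(benzyloxy)-6-fluorophenyl]-3-[3,4-bis(benzyloxy)phenyl]-3-[(tert-butyldimethylsilyl)oxy]propan-1-ol | OC(c1c(F)cc(OCc2ccccc2)cc1OCc1ccccc1)[C@@H](OCc1ccccc1)[C@H](O[Si](C)(C)C(C)(C)C)c1ccc(OCc2ccccc2)c(OCc2ccccc2)c1
F5 | step 11 | 4β-[(2,6-dimethylphenyl)sulfanyl]-3,5,7,3',4'-penta-O-benzylepicatechin | c1c(OCc2ccccc2)cc(OCc2ccccc2)c2c1O[C@H](c1ccc(OCc3ccccc3)c(OCc3ccccc3)c1)[C@H](OCc1ccccc1)[C@H]2Sc1c(C)cccc1C
F6 | step 11 | 8-bromo-5,7,3',4'-tetra-O-benzylepicatechin-(4β→8)-4β-[(2,6-dimethylphenyl)sulfanyl]-3,5,7,3',4'-penta-O-benzylepicatechin | Brc1c(OCc2ccccc2)cc(OCc2ccccc2)c2c1O[C@H](c1ccc(OCc3ccccc3)c(OCc3ccccc3)c1)[C@H](O)[C@H]2c1c(OCc2ccccc2)cc(OCc2ccccc2)c2c1O[C@H](c1ccc(OCc3ccccc3)c(OCc3ccccc3)c1)[C@H](OCc1ccccc1)[C@H]2Sc1c(C)cccc1C
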